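A direct plan would build the ether by O-arylation of a catechol: veratrole A1 would be dilithiated and brominated to 1,4-dibromo-2,3-dimethoxybenzene A2, demethylated to 3,6-dibromocatechol A3, and A3 would be mono-arylated with the (2,4-dibromophenyl)(2,4,6-trimethoxyphenyl)iodonium tosylate A4. Its weakest steps would be:
- the mono-O-arylation of the free catechol, because trivalent iodine would tend to oxidise a catechol to the o-quinone and only stoichiometry would hold back a second arylation;
- the double ortho-lithiation and bromination, because incomplete dilithiation would leave a monobromide that is hard to remove;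
- the cleavage of both methyl ethers, which would add a step without adding complexity.

The ether is disconnected at O–C2 of ring A while ring A is still a cyclohexane-1,3-dione. The key step, a carbenoid O–H insertion of 2,4-dibromophenol into 2-diazocyclohexane-1,3-dione, would forge that bond at the carbon lying between the two carbonyls. These become C1–OH and, through the vinylogous acid bromide, C3–Br; the mirror symmetry of the dione makes the choice between them immaterial. Ring A would be aromatised afterwards and C6–Br placed ortho to the new OH. No catechol, no aryl–metal species and no O-methyl group appears, so selective mono-arylation, dilithiation and ether cleavage would have no counterpart.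

Key step: step 2

Remark: ring A is the phenol ring (C1–OH, C2–OAr, C3–Br, C6–Br) and ring B the 2,4-dibromophenyl ring. Compound 4 is written as the diketone, although it should exist mainly as its enol, 2-(2,4-dibromophenoxy)-3-hydroxycyclohex-2-en-1-one.

Step 1
Reactants: 1 cyclohexane-1,3-dione
Product: 2 2-diazocyclohexane-1,3-dione
Conditions: 4-acetamidobenzenesulfonyl azide (1.05 equiv), Et3N (1.1 equiv), MeCN, 0 °C → rt
Reagents that add atoms: 4-acetamidobenzenesulfonyl azide, CC(=O)Nc1ccc(cc1)S(=O)(=O)N=[N+]=[N-]
Why: Regitz diazo transfer to the doubly activated C2 methylene of a 1,3-diketone, with the sulfonamide by-product removed by filtration and a basic wash.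

Step 2
Reactants: 2 2-diazocyclohexane-1,3-dione; 3 2,4-dibromophenol
Product: 4 2-(2,4-dibromophenoxy)cyclohexane-1,3-dione
Conditions: 3 (1.5 equiv), Rh2(OAc)4 (1 mol%), PhCF3, 70 °C, slow addition of 2
Reagents that add atoms: none
Why: Rh2(OAc)4 would strip N2 from 2 to give an electrophilic acceptor/acceptor rhodium carbenoid, whose carbene carbon is attacked by the phenol oxygen of 3 to give an oxonium ylide that collapses by proton transfer to the 2-aryloxy-1,3-dione. The closest known reaction type is the dirhodium-catalysed O–H insertion of 2-diazo-1,3-dicarbonyl compounds into alcohols and phenols. No ring is closed and no stereocentre is formed; the bond made is O–C2 of the future ring A. The step needs O–H insertion to win over Wolff ring contraction, attack of the carbenoid on the arene (cyclopropanation or C–H insertion) and insertion into the enol OH of the product. The two bromines deactivate ring B towards the carbenoid, the phenol is kept in excess while 2 is added slowly, and metal catalysis at 70 °C should stay below the onset of the thermal Wolff path. Because 2 is mirror-symmetric there is no regiochemistry to control.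

Step 3
Reactants: 4 2-(2,4-dibromophenoxy)cyclohexane-1,3-dione
Product: 5 3-bromo-2-(2,4-dibromophenoxy)cyclohex-2-en-1-one
Conditions: (COBr)2 (1.2 equiv), DMF (cat.), CH2Cl2, 0 °C → rt
Reagents that add atoms: oxalyl bromide, BrC(=O)C(=O)Br
Why: Vinylogous acid bromide formation (Vilsmeier-type activation of the enol oxygen, then addition–elimination by bromide), which can occur only once and gives the same product from either carbonyl of the symmetric dione, so that C3–Br is set without any aromatic substitution.

Step 4
Reactants: 5 3-bromo-2-(2,4-dibromophenoxy)cyclohex-2-en-1-one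
Product: 8 3-bromo-2-(2,4-dibromophenoxy)phenol, via cross-conjugated lithium dienolate 6 (not isolated), via α'-bromo enone 7 (not isolated)
Conditions: LiN(SiMe3)2 (1.05 equiv), THF, −78 °C; cannulated into NBS (1.0 equiv), THF, −78 °C; then DBU (2.5 equiv), −78 °C → rt; aq NH4Cl
Reagents that add atoms: none
Why: Bromination–dehydrobromination aromatisation of a cyclohexenone, in which kinetic α'-deprotonation at C6 gives 6, NBS brominates it to 7 and DBU removes HBr (C6–Br, C5–H) to a dienone that tautomerises to the phenol under the drive of aromatisation, while the vinyl and aryl C–Br bonds stay inert and any γ-bromide formed would lose HBr to the same phenol.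

Step 5
Reactants: 8 3-bromo-2-(2,4-dibromophenoxy)phenol
Product: 9 3,6-dibromo-2-(2,4-dibromophenoxy)phenol
Conditions: NBS (1.0 equiv), i-Pr2NH (10 mol%), CH2Cl2, 0 °C
Reagents that add atoms: N-bromosuccinimide, O=C1CCC(=O)N1Br
Why: Amine-mediated ortho-selective bromination of a 2-substituted phenol, in which the N-bromoamine formed from NBS is hydrogen-bonded to the phenol OH and delivers bromine to C6, the only free ortho position, while ring B (two bromines, no free OH) is too deactivated to compete and one equivalent of NBS limits attack at C4.

Compound list
1 | cyclohexane-1,3-dione | O=C1CCCC(=O)C1 | starting material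
2 | 2-diazocyclohexane-1,3-dione | [N-]=[N+]=C1C(=O)CCCC1=O | intermediate
3 | 2,4-dibromophenol | Oc1ccc(Br)cc1Br | starting material
4 | 2-(2,4-dibromophenoxy)cyclohexane-1,3-dione | O=C1CCCC(=O)C1Oc1ccc(Br)cc1Br | intermediate
5 | 3-bromo-2-(2,4-dibromophenoxy)cyclohex-2-en-1-one | O=C1CCCC(Br)=C1Oc1ccc(Br)cc1Br | intermediate
6 | lithium 5-bromo-6-(2,4-dibromophenoxy)cyclohexa-1,5-dien-1-olate | [Li+].[O-]C1=CCCC(Br)=C1Oc1ccc(Br)cc1Br | intermediate
7 | 3,6-dibromo-2-(2,4-dibromophenoxy)cyclohex-2-en-1-one (racemic) | O=C1C(Br)CCC(Br)=C1Oc1ccc(Br)cc1Br | intermediate
8 | 3-bromo-2-(2,4-dibromophenoxy)phenol | Oc1cccc(Br)c1Oc1ccc(Br)cc1Br | intermediate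
9 | 3,6-dibromo-2-(2,4-dibromophenoxy)phenol (achiral) | Oc1c(Br)ccc(Br)c1Oc1ccc(Br)cc1Br | target

Total step count: 5. Longest linear sequence: 5.

Steps most likely to fail

Step 4. The amide base or DBU could add to the β-bromo enone carbon C3 (addition–elimination) in place of α'-deprotonation, or proton exchange between the dienolate and the bromo ketone could scramble the degree of bromination. The fallback buys ring A aromatic and uses no enolate. It sets out from 3: nucleophilic aromatic substitution on purchased 3-bromo-2-fluorobenzaldehyde F1 (K2CO3, DMF, 80 °C; the fluoride ortho to the formyl group leaves) would give 3-bromo-2-(2,4-dibromophenoxy)benzaldehyde F2. Baeyer–Villiger oxidation (mCPBA, CH2Cl2), with aryl migration favoured by the ortho aryloxy donor, would give 3-bromo-2-(2,4-dibromophenoxy)phenyl formate F3. Hydrolysis (aq NaOH, THF) would release 8, where the route is rejoined.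

Step 5. Bromination para to the hydroxyl group (C4) could compete with or follow the ortho bromination. The fallback places the C6 bromine before ring A is aromatic, where enolate chemistry and not phenol directing effects decides the position. It sets out from 5: two consecutive kinetic enolate brominations (LiN(SiMe3)2, THF, −78 °C, then NBS, carried out twice, passing through 7) would give 3,6,6-tribromo-2-(2,4-dibromophenoxy)cyclohex-2-en-1-one F4. Treatment with DBU would remove HBr across C5–C6, and the resulting dienone would tautomerise directly to 9.

Step 2. The carbenoid could be diverted into Wolff ring contraction, attack on the arene or insertion into the enol OH of the product, so that little 4 is formed. The fallback forms the O–C2 bond by epoxide opening and needs no carbene. It sets out from 3: with purchased 2,3-epoxycyclohexan-1-one F5 and K2CO3 in DMF at 80 °C the phenoxide would open the epoxide at the carbon next to the carbonyl to give trans-2-(2,4-dibromophenoxy)-3-hydroxycyclohexan-1-one F6, which would lose water in the same pot to give 2-(2,4-dibromophenoxy)cyclohex-2-en-1-one F7. Br2 in CH2Cl2 at −78 °C would add across the enol-ether double bond to give trans-2,3-dibromo-2-(2,4-dibromophenoxy)cyclohexan-1-one F8. Et3N would then take out HBr through the oxygen-stabilised C2 cation, whose only neighbouring hydrogen is on C3, and this gives 5, where the route is rejoined.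

Further compounds
F1 | step 4 | 3-bromo-2-fluorobenzaldehyde | O=Cc1cccc(Br)c1F
F2 | step 4 | 3-bromo-2-(2,4-dibromophenoxy)benzaldehyde | O=Cc1cccc(Br)c1Oc1ccc(Br)cc1Br
F3 | step 4 | 3-bromo-2-(2,4-dibromophenoxy)phenyl formate | O=COc1cccc(Br)c1Oc1ccc(Br)cc1Br
F4 | step 5 | 3,6,6-tribromo-2-(2,4-dibromophenoxy)cyclohex-2-en-1-one | O=C1C(Br)(Br)CCC(Br)=C1Oc1ccc(Br)cc1Br
F5 | step 2 | 2,3-epoxycyclohexan-1-one (7-oxabicyclo[4.1.0]heptan-2-one; racemic, one enantiomer drawn) | O=C1CCC[C@H]2O[C@@H]12
F6 | step 2 | trans-2-(2,4-dibromophenoxy)-3-hydroxycyclohexan-1-one (racemic, one enantiomer drawn) | O=C1CCC[C@H](O)[C@H]1Oc1ccc(Br)cc1Br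
F7 | step 2 | 2-(2,4-dibromophenoxy)cyclohex-2-en-1-one | O=C1CCCC=C1Oc1ccc(Br)cc1Br
F8 | step 2 | trans-2,3-dibromo-2-(2,4-dibromophenoxy)cyclohexan-1-one (racemic, one enantiomer drawn) | O=C1CCC[C@H](Br)[C@]1(Br)Oc1ccc(Br)cc1Br
A1 | direct plan | veratrole (1,2-dimethoxybenzene) | COc1ccccc1OC
A2 | direct plan | 1,4-dibromo-2,3-dimethoxybenzene | COc1c(Br)ccc(Br)c1OC
A3 | direct plan | 3,6-dibromobenzene-1,2-diol (3,6-dibromocatechol) | Oc1c(Br)ccc(Br)c1O
A4 | direct plan | (2,4-dibromophenyl)(2,4,6-trimethoxyphenyl)iodonium 4-methylbenzenesulfonate | COc1cc(OC)c([I+]c2ccc(Br)cc2Br)c(OC)c1.Cc1ccc(cc1)S(=O)(=O)[O-]
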